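The disconnection cuts ring A between the carbinol carbon C3 and the quaternary C4. A single ring B cyclohexanone, made from (4S)-limonene oxide, carries the C8 carbinol, the C10 quaternary centre with a 3-oxopropyl arm and the C5 isopropenyl group. Hydrogen atom transfer to the isopropenyl group makes the tertiary C4 radical, which adds to the C3 aldehyde: one operation closes ring A cis-fused, creates the gem-dimethyl C4 and sets C3 as the equatorial alcohol. The step exploits the 3-hydroxy-4,4-dimethyl unit of ring A. The side chain is then added to the C9 ketone and C9 is set by hydrogenation directed by the C8 hydroxyl.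

Key step: step 8

Assumption: the target is taken with H-5 and the C10 methyl on the same face of the decalin (cis-fused rings A and B; 3S,5S,8R,9R,10S), and the route is built for this isomer. Positions are numbered as in polypodanes (C1 to C10 in the decalin, C11 onward in the side chain, C30 the primary carbinol carbon).

**Route**

Step 1
Reactants: 1 (4S)-limonene 1,2-oxide (commercial cis/trans mixture)
Product: 2 (1R,2R,4S)-1-methyl-4-(prop-1-en-2-yl)cyclohexane-1,2-diol
Conditions: H2O, H2SO4 (cat.), THF, 0 °C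
Reagents that add atoms: water, O
Why: Acid-catalysed epoxide hydrolysis by trans-diaxial opening (Fürst–Plattner rule), in which the cis oxide is attacked at C1 and the trans oxide at C2, so both should converge on the same trans-diol whose tertiary hydroxyl is cis to the isopropenyl group.

Step 2
Reactants: 2 (1R,2R,4S)-1-methyl-4-(prop-1-en-2-yl)cyclohexane-1,2-diol
Product: 3 (2R,5S)-2-hydroxy-2-methyl-5-(prop-1-en-2-yl)cyclohexan-1-one
Conditions: IBX, DMSO, rt
Reagents that add atoms: none
Why: IBX oxidation of the secondary alcohol of a 1,2-diol should give the α-hydroxy ketone without glycol cleavage and without touching a stereocentre.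

Step 3
Reactants: 3 (2R,5S)-2-hydroxy-2-methyl-5-(prop-1-en-2-yl)cyclohexan-1-one
Product: 4 (2R,5S)-2-methyl-5-(prop-1-en-2-yl)-2-(triethylsilyloxy)cyclohexan-1-one
Conditions: TESOTf, 2,6-lutidine, CH2Cl2, −78 °C to 0 °C
Reagents that add atoms: triethylsilyl triflate, CC[Si](CC)(CC)OS(=O)(=O)C(F)(F)F
Why: Silylation of the hindered tertiary alcohol with the silyl triflate, which guards against α-ketol rearrangement and O-alkylation in the enolate steps.

Step 4
Reactants: 4 (2R,5S)-2-methyl-5-(prop-1-en-2-yl)-2-(triethylsilyloxy)cyclohexan-1-one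
Product: 6 (2R,5S,6R)-6-allyl-2-methyl-5-(prop-1-en-2-yl)-2-(triethylsilyloxy)cyclohexan-1-one (major epimer; allyl trans to isopropenyl), via lithium enolate 5 (not isolated)
Conditions: LiN(iPr)2, THF, −78 °C; allyl bromide, −78 °C to −30 °C
Reagents that add atoms: allyl bromide, C=CCBr
Why: Enolate alkylation in which C6 is the only enolisable position (C2 is quaternary), so the enolate forms regiospecifically; the configuration at C6 does not matter because this centre is enolised again in step 5.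

Step 5
Reactants: 6 (2R,5S,6R)-6-allyl-2-methyl-5-(prop-1-en-2-yl)-2-(triethylsilyloxy)cyclohexan-1-one
Product: 8 (2R,5R,6S)-6-allyl-2,6-dimethyl-5-(prop-1-en-2-yl)-2-(triethylsilyloxy)cyclohexan-1-one (allyl cis to isopropenyl), via lithium enolate 7 (not isolated)
Conditions: LiN(iPr)2, THF, −78 °C to 0 °C; MeI, DMPU, −78 °C to −20 °C
Reagents that add atoms: iodomethane, CI
Why: Alkylation of the tetrasubstituted enolate, in which iodomethane should approach anti to the neighbouring pseudoaxial isopropenyl group, so that the methyl ends trans and the allyl arm cis to it (the C10 quaternary centre).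

Step 6
Reactants: 8 (2R,5R,6S)-6-allyl-2,6-dimethyl-5-(prop-1-en-2-yl)-2-(triethylsilyloxy)cyclohexan-1-one
Product: 10 (2R,5R,6S)-6-(3-hydroxypropyl)-2,6-dimethyl-5-(prop-1-en-2-yl)-2-(triethylsilyloxy)cyclohexan-1-one, via alkylborane 9 (not isolated)
Conditions: (Me2CHCHMe)2BH (from BH3·THF and 2-methylbut-2-ene), THF, 0 °C; then NaOH, H2O2, 0 °C to rt
Reagents that add atoms: hydrogen peroxide, OO
Why: Hydroboration–oxidation in which the bulky dialkylborane should add anti-Markovnikov to the monosubstituted allyl alkene far faster than to the hindered 1,1-disubstituted isopropenyl group, while the non-enolisable, doubly neopentyl ketone is left alone.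

Step 7
Reactants: 10 (2R,5R,6S)-6-(3-hydroxypropyl)-2,6-dimethyl-5-(prop-1-en-2-yl)-2-(triethylsilyloxy)cyclohexan-1-one
Product: 11 3-[(1S,3R,6R)-1,3-dimethyl-2-oxo-6-(prop-1-en-2-yl)-3-(triethylsilyloxy)cyclohexyl]propanal
Conditions: IBX, DMSO, rt
Reagents that add atoms: none
Why: IBX oxidation of the primary alcohol to the aldehyde; the ketone has no α-hydrogen, so the keto aldehyde cannot undergo an intramolecular aldol reaction.

Step 8
Reactants: 11 3-[(1S,3R,6R)-1,3-dimethyl-2-oxo-6-(prop-1-en-2-yl)-3-(triethylsilyloxy)cyclohexyl]propanal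
Product: 14 (2R,4aR,6S,8aS)-6-hydroxy-2,5,5,8a-tetramethyl-2-(triethylsilyloxy)octahydronaphthalen-1(2H)-one (cis-fused), via tertiary C4 radical 12 (not isolated), via C3 alkoxyl radical 13 (not isolated)
Conditions: Fe(acac)3 (50 mol %), PhSiH3, EtOH/(CH2OH)2, 60 °C
Reagents that add atoms: none
Why: Mukaiyama-type hydrogen atom transfer from the Fe–H species formed from Fe(acac)3 and PhSiH3 to the CH2 terminus of the isopropenyl group, the only alkene in 11, gives the tertiary C4 radical 12, which adds to the aldehyde carbon C3 to give the alkoxyl radical 13, and this is reduced to the alkoxide and protonated by ethanol. The closest known reaction type is the Fe(acac)3/PhSiH3 reductive radical cyclization of alkene-tethered ketones, the hydride-initiated counterpart of the classical Bu3SnH cyclization of alkyl radicals onto aldehydes. Ring A closes in the 6-exo-trig mode onto C=O through a chair in which C1 is axial and C4 equatorial on ring B, and the cis ring fusion follows from the cis arrangement of the C5 and C10 arms that step 5 has put in place. The new stereocentre C3 is controlled by this chair: the carbonyl oxygen takes the equatorial site, away from the axial C5–C6 bond, and because the addition is reversible (β-scission of 13) the more stable equatorial alkoxyl radical should be the one that is trapped, which places O-3 cis to the C10 methyl and to H-5. The step needs the aldehyde to be chosen over the C9 ketone, which is secured by ring size (attack at C9 would be 4-exo), and it needs cyclization to outrun simple reduction of 12, which the intramolecular 6-exo closure onto an unhindered aldehyde favours.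

Step 9
Reactants: 14 (2R,4aR,6S,8aS)-6-hydroxy-2,5,5,8a-tetramethyl-2-(triethylsilyloxy)octahydronaphthalen-1(2H)-one
Product: 15 (2R,4aR,6S,8aS)-2,5,5,8a-tetramethyl-2,6-bis(triethylsilyloxy)octahydronaphthalen-1(2H)-one
Conditions: TESCl, imidazole, DMAP (cat.), DMF, rt
Reagents that add atoms: chlorotriethylsilane, CC[Si](CC)(CC)Cl
Why: Silylation of the secondary C3 alcohol, so that only the tertiary alcohol made in step 15 can be dehydrated in step 16.

Step 10
Reactants: 16 (2E,6E)-farnesyl acetate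
Product: 17 (2E,6E,10E)-12-hydroxy-3,7,11-trimethyldodeca-2,6,10-trien-1-yl acetate
Conditions: SeO2 (cat.), t-BuOOH, salicylic acid (cat.), CH2Cl2, 0 °C to rt
Reagents that add atoms: tert-butyl hydroperoxide, CC(C)(C)OO
Why: SeO2 allylic oxidation (ene reaction then [2,3]-sigmatropic shift), which is selective for the (E)-methyl group of the terminal trisubstituted alkene and should give the (E)-allylic alcohol, the alkene next to the acetate being deactivated.

Step 11
Reactants: 17 (2E,6E,10E)-12-hydroxy-3,7,11-trimethyldodeca-2,6,10-trien-1-yl acetate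
Product: 18 (2E,6E,10E)-12-(tert-butyldiphenylsilyloxy)-3,7,11-trimethyldodeca-2,6,10-trien-1-yl acetate
Conditions: TBDPSCl, imidazole, CH2Cl2, rt
Reagents that add atoms: tert-butylchlorodiphenylsilane, CC(C)(C)[Si](Cl)(c1ccccc1)c1ccccc1
Why: Silylation of the primary allylic alcohol with a group that survives the later selective removal of the triethylsilyl ethers.

Step 12
Reactants: 18 (2E,6E,10E)-12-(tert-butyldiphenylsilyloxy)-3,7,11-trimethyldodeca-2,6,10-trien-1-yl acetate
Product: 19 [(3E,7E,11E)-13-(tert-butyldiphenylsilyloxy)-4,8,12-trimethyltrideca-3,7,11-trien-1-yl](isopropoxy)dimethylsilane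
Conditions: (iPrO)Me2SiCH2MgCl, Li2CuCl4 (cat.), THF, −20 °C to 0 °C
Reagents that add atoms: (isopropoxydimethylsilyl)methylmagnesium chloride, CC(C)O[Si](C)(C)C[Mg]Cl
Why: Li2CuCl4-catalysed substitution of the primary allylic acetate by the Grignard reagent (Fouquet–Schlosser coupling), which should occur at the unhindered α-carbon with retention of the (E)-alkene and adds the carbon that becomes C11.

Step 13
Reactants: 19 [(3E,7E,11E)-13-(tert-butyldiphenylsilyloxy)-4,8,12-trimethyltrideca-3,7,11-trien-1-yl](isopropoxy)dimethylsilane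
Product: 20 (3E,7E,11E)-13-(tert-butyldiphenylsilyloxy)-4,8,12-trimethyltrideca-3,7,11-trien-1-ol
Conditions: H2O2, KF, KHCO3, THF/MeOH, rt
Reagents that add atoms: hydrogen peroxide, OO
Why: Tamao–Fleming oxidation of the alkoxysilane C–Si bond to C–OH, under conditions that leave the trisubstituted alkenes and the TBDPS ether intact.

Step 14
Reactants: 20 (3E,7E,11E)-13-(tert-butyldiphenylsilyloxy)-4,8,12-trimethyltrideca-3,7,11-trien-1-ol
Product: 21 tert-butyl{[(2E,6E,10E)-13-iodo-2,6,10-trimethyltrideca-2,6,10-trien-1-yl]oxy}diphenylsilane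
Conditions: I2, PPh3, imidazole, CH2Cl2, 0 °C
Reagents that add atoms: iodine, II
Why: Appel-type iodination of the primary homoallylic alcohol by SN2 displacement of the oxyphosphonium group.

Step 15
Reactants: 21 tert-butyl{[(2E,6E,10E)-13-iodo-2,6,10-trimethyltrideca-2,6,10-trien-1-yl]oxy}diphenylsilane; 15 (2R,4aR,6S,8aS)-2,5,5,8a-tetramethyl-2,6-bis(triethylsilyloxy)octahydronaphthalen-1(2H)-one
Product: 23 C9 carbinol (9-hydroxy adduct carrying the full side chain at C9; 3,8-bis-O-TES and 30-O-TBDPS), via organolithium 22 (not isolated)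
Conditions: 21, t-BuLi (2.1 equiv), Et2O, −78 °C; then 15, −78 °C to −20 °C; then H2O at −20 °C
Reagents that add atoms: none
Why: Iodine–lithium exchange gives the primary alkyllithium, which should add to the C9 ketone because this ketone has no α-hydrogen and cannot be enolised; the cold quench guards against silyl migration from O-8, and the configuration formed at C9 is erased in step 16.

Step 16
Reactants: 23 C9 carbinol
Product: 25 9(11)-alkene (exocyclic C9=C11; 3,8-bis-O-TES and 30-O-TBDPS), via sulfamate ester 24 (not isolated)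
Conditions: Burgess reagent (MeO2CN–SO2NEt3), toluene, 50 °C
Reagents that add atoms: none
Why: Burgess dehydration by syn elimination of the sulfamate ester; C8 and C10 are quaternary, so the only β-hydrogens are on C11 and the exocyclic C9=C11 alkene is the only possible elimination product, its E/Z geometry being irrelevant.

Step 17
Reactants: 25 9(11)-alkene (3,8-bis-O-TES and 30-O-TBDPS)
Product: 26 9(11)-alkene 3,8-diol (30-O-TBDPS)
Conditions: HF·pyridine, pyridine, THF, 0 °C to rt
Reagents that add atoms: none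
Why: Buffered HF·pyridine should cleave the two triethylsilyl ethers and leave the more robust primary TBDPS ether, which frees the C8 hydroxyl as directing group while the terminal oxygen stays masked.

Step 18
Reactants: 26 9(11)-alkene 3,8-diol (30-O-TBDPS)
Product: 27 30-O-(tert-butyldiphenylsilyl) derivative of the target
Conditions: [Rh(nbd)(dppb)]BF4 (cat.), H2 (60 bar), CH2Cl2, rt
Reagents that add atoms: none
Why: Hydroxyl-directed homogeneous hydrogenation, in which the cationic complex binds the allylic tertiary C8 hydroxyl and should deliver H2 to the C9=C11 face syn to it, so H-9 ends cis to O-8 and C11 trans; the isolated trisubstituted side-chain alkenes have no free hydroxyl nearby and should not be reduced by this catalyst.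

Step 19
Reactants: 27 30-O-(tert-butyldiphenylsilyl) derivative of the target
Product: 28 target
Conditions: Bu4NF, THF, 0 °C to rt
Reagents that add atoms: none
Why: Fluoride cleavage of the primary silyl ether, which should leave the tertiary and secondary alcohols and the three (E)-alkenes untouched.

**Compound list**

1 | (4S)-limonene 1,2-oxide (cis/trans mixture) | CC1(O2)CC[C@H](C(C)=C)CC12 | starting material
2 | (1R,2R,4S)-1-methyl-4-(prop-1-en-2-yl)cyclohexane-1,2-diol | O[C@@H]1C[C@@H](C(C)=C)CC[C@@]1(C)O | intermediate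
3 | (2R,5S)-2-hydroxy-2-methyl-5-(prop-1-en-2-yl)cyclohexan-1-one | O=C1C[C@@H](C(C)=C)CC[C@@]1(C)O | intermediate
4 | (2R,5S)-2-methyl-5-(prop-1-en-2-yl)-2-(triethylsilyloxy)cyclohexan-1-one | O=C1C[C@@H](C(C)=C)CC[C@@]1(C)O[Si](CC)(CC)CC | intermediate
5 | lithium enolate of 4 (not isolated) | [Li]OC1=C[C@@H](C(C)=C)CC[C@@]1(C)O[Si](CC)(CC)CC | intermediate
6 | (2R,5S,6R)-6-allyl-2-methyl-5-(prop-1-en-2-yl)-2-(triethylsilyloxy)cyclohexan-1-one (major epimer) | O=C1[C@H](CC=C)[C@@H](C(C)=C)CC[C@@]1(C)O[Si](CC)(CC)CC | intermediate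
7 | lithium enolate of 6 (not isolated) | [Li]OC1=C(CC=C)[C@@H](C(C)=C)CC[C@@]1(C)O[Si](CC)(CC)CC | intermediate
8 | (2R,5R,6S)-6-allyl-2,6-dimethyl-5-(prop-1-en-2-yl)-2-(triethylsilyloxy)cyclohexan-1-one | O=C1[C@@](C)(CC=C)[C@@H](C(C)=C)CC[C@@]1(C)O[Si](CC)(CC)CC | intermediate
9 | alkylbis(3-methylbutan-2-yl)borane from 8 (not isolated) | O=C1[C@@](C)(CCCB(C(C)C(C)C)C(C)C(C)C)[C@@H](C(C)=C)CC[C@@]1(C)O[Si](CC)(CC)CC | intermediate
10 | (2R,5R,6S)-6-(3-hydroxypropyl)-2,6-dimethyl-5-(prop-1-en-2-yl)-2-(triethylsilyloxy)cyclohexan-1-one | O=C1[C@@](C)(CCCO)[C@@H](C(C)=C)CC[C@@]1(C)O[Si](CC)(CC)CC | intermediate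
11 | 3-[(1S,3R,6R)-1,3-dimethyl-2-oxo-6-(prop-1-en-2-yl)-3-(triethylsilyloxy)cyclohexyl]propanal | O=C1[C@@](C)(CCC=O)[C@@H](C(C)=C)CC[C@@]1(C)O[Si](CC)(CC)CC | intermediate
12 | tertiary C4 radical from 11 (not isolated) | O=C1[C@@](C)(CCC=O)[C@@H]([C](C)C)CC[C@@]1(C)O[Si](CC)(CC)CC | intermediate
13 | C3 alkoxyl radical of the cis-decalin (not isolated) | O=C1[C@@]2(C)CC[C@H]([O])C(C)(C)[C@H]2CC[C@@]1(C)O[Si](CC)(CC)CC | intermediate
14 | (2R,4aR,6S,8aS)-6-hydroxy-2,5,5,8a-tetramethyl-2-(triethylsilyloxy)octahydronaphthalen-1(2H)-one | O=C1[C@@]2(C)CC[C@H](O)C(C)(C)[C@H]2CC[C@@]1(C)O[Si](CC)(CC)CC | intermediate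
15 | (2R,4aR,6S,8aS)-2,5,5,8a-tetramethyl-2,6-bis(triethylsilyloxy)octahydronaphthalen-1(2H)-one | O=C1[C@@]2(C)CC[C@H](O[Si](CC)(CC)CC)C(C)(C)[C@H]2CC[C@@]1(C)O[Si](CC)(CC)CC | intermediate
16 | (2E,6E)-farnesyl acetate | CC(C)=CCC/C(C)=C/CC/C(C)=C/COC(C)=O | starting material
17 | (2E,6E,10E)-12-hydroxy-3,7,11-trimethyldodeca-2,6,10-trien-1-yl acetate | C/C(=C\CC/C(C)=C/CC/C(C)=C/COC(C)=O)CO | intermediate
18 | (2E,6E,10E)-12-(tert-butyldiphenylsilyloxy)-3,7,11-trimethyldodeca-2,6,10-trien-1-yl acetate | C/C(=C\CC/C(C)=C/CC/C(C)=C/COC(C)=O)CO[Si](C(C)(C)C)(c1ccccc1)c1ccccc1 | intermediate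
19 | [(3E,7E,11E)-13-(tert-butyldiphenylsilyloxy)-4,8,12-trimethyltrideca-3,7,11-trien-1-yl](isopropoxy)dimethylsilane | C/C(=C\CC/C(C)=C/CC/C(C)=C/CC[Si](C)(C)OC(C)C)CO[Si](C(C)(C)C)(c1ccccc1)c1ccccc1 | intermediate
20 | (3E,7E,11E)-13-(tert-butyldiphenylsilyloxy)-4,8,12-trimethyltrideca-3,7,11-trien-1-ol | C/C(=C\CC/C(C)=C/CC/C(C)=C/CCO)CO[Si](C(C)(C)C)(c1ccccc1)c1ccccc1 | intermediate
21 | tert-butyl{[(2E,6E,10E)-13-iodo-2,6,10-trimethyltrideca-2,6,10-trien-1-yl]oxy}diphenylsilane | C/C(=C\CC/C(C)=C/CC/C(C)=C/CCI)CO[Si](C(C)(C)C)(c1ccccc1)c1ccccc1 | intermediate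
22 | organolithium from 21 (not isolated) | C/C(=C\CC/C(C)=C/CC/C(C)=C/CC[Li])CO[Si](C(C)(C)C)(c1ccccc1)c1ccccc1 | intermediate
23 | C9 carbinol (3,8-bis-O-TES, 30-O-TBDPS, 9-hydroxy; side chain on C9 cis to the C10 methyl) | C/C(=C\CC/C(C)=C/CC/C(C)=C/CC[C@]1(O)[C@@]2(C)CC[C@H](O[Si](CC)(CC)CC)C(C)(C)[C@H]2CC[C@@]1(C)O[Si](CC)(CC)CC)CO[Si](C(C)(C)C)(c1ccccc1)c1ccccc1 | intermediate
24 | triethylammonium sulfamate ester of 23 (not isolated) | C/C(=C\CC/C(C)=C/CC/C(C)=C/CC[C@]1(OS(=O)(=O)[N-]C(=O)OC)[C@@]2(C)CC[C@H](O[Si](CC)(CC)CC)C(C)(C)[C@H]2CC[C@@]1(C)O[Si](CC)(CC)CC)CO[Si](C(C)(C)C)(c1ccccc1)c1ccccc1.CC[NH+](CC)CC | intermediate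
25 | 9(11)-alkene (3,8-bis-O-TES, 30-O-TBDPS; C9=C11 geometry not defined) | C/C(=C\CC/C(C)=C/CC/C(C)=C/CC=C1[C@@]2(C)CC[C@H](O[Si](CC)(CC)CC)C(C)(C)[C@H]2CC[C@@]1(C)O[Si](CC)(CC)CC)CO[Si](C(C)(C)C)(c1ccccc1)c1ccccc1 | intermediate
26 | 9(11)-alkene 3,8-diol (30-O-TBDPS) | C/C(=C\CC/C(C)=C/CC/C(C)=C/CC=C1[C@@]2(C)CC[C@H](O)C(C)(C)[C@H]2CC[C@@]1(C)O)CO[Si](C(C)(C)C)(c1ccccc1)c1ccccc1 | intermediate
27 | 30-O-(tert-butyldiphenylsilyl) derivative of the target | C/C(=C\CC/C(C)=C/CC/C(C)=C/CC[C@@H]1[C@@]2(C)CC[C@H](O)C(C)(C)[C@H]2CC[C@@]1(C)O)CO[Si](C(C)(C)C)(c1ccccc1)c1ccccc1 | intermediate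
28 | target | C/C(=C\CC/C(C)=C/CC/C(C)=C/CC[C@@H]1[C@@]2(C)CC[C@H](O)C(C)(C)[C@H]2CC[C@@]1(C)O)CO | target

**Step count.** Total: 19 steps. Longest linear sequence: 14 steps (steps 1 to 9 and 15 to 19); the side-chain iodide 21 takes 5 steps (10 to 14).

**Steps most likely to fail**

Step 8. The tertiary radical may be reduced to an isopropyl group before it cyclises, the reversible carbonyl addition may not be trapped, or the oxygen may be placed axial. The fallback sets out from 11 and comes back at 14. The aldehyde is converted into a nitrile (I2, aqueous NH3, THF) to give the cyano ketone F1. The same Fe(acac)3/PhSiH3 hydrogen atom transfer then closes ring A onto the nitrile, a practically irreversible 6-exo-dig addition, and hydrolysis of the imine (aqueous oxalic acid) gives the 3,9-diketone F2. An equilibrating Meerwein–Ponndorf–Verley reduction (Al(OiPr)3, iPrOH, 80 °C) should reduce only the accessible C3 ketone and settle on the more stable equatorial alcohol 14.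

Step 18. The very hindered exocyclic alkene may be hydrogenated so slowly that side-chain alkenes are reduced or isomerised first, or hydrogen may be delivered from the open face. The fallback sets out from 15 and comes back at 27; it sets C9 before the polyene is attached. Methylenation of 15 by Cp2TiMe2 (toluene, 70 °C) gives the exocyclic methylene compound F3. Addition of PhSO2I (from PhSO2Na and I2) followed by elimination by DBU gives the vinyl sulfone F4, and Bu4NF then frees both hydroxyls to give the diol F5. Hydroxyl-directed hydrogenation over [Ir(cod)(PCy3)(py)]PF6 (H2, CH2Cl2), now without any competing alkene, gives the saturated sulfone F6, in which H-9 is cis to O-8. Acetate 18 is converted (K2CO3, MeOH) into the allylic alcohol F7 and then (CBr4, PPh3) into the allylic bromide F8. The trianion of F6 (n-BuLi, 3 equiv, THF/HMPA, −78 °C) is alkylated by F8 at C11 to give the alkylated sulfone F9, and reductive desulfonylation (Na(Hg), Na2HPO4, MeOH) gives 27.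

Step 15. The doubly neopentyl ketone may resist the long-chain organolithium (hydride transfer or no addition), or the triethylsilyl group may migrate from O-8 to the new alkoxide. The fallback sets out from 15 and comes back at 23; it uses a small nucleophile and joins the chain at C11. Dimethylsulfonium methylide (Me3SI, n-BuLi, THF, 0 °C) converts 15 into the spiro-epoxide F10. Acetate 18 is converted into the allylic sulfone F11 (PhSO2Na, Pd(PPh3)4 cat., THF/MeOH). Lithiated F11 (n-BuLi, THF, −78 °C, then BF3·OEt2) opens F10 at its CH2 carbon to give the hydroxy sulfone F12. Hydride desulfonylation of the allylic sulfone (LiBHEt3, PdCl2(dppp) cat., THF, 0 °C) gives 23.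

Further compounds
F1 | step 8 | 3-[(1S,3R,6R)-1,3-dimethyl-2-oxo-6-(prop-1-en-2-yl)-3-(triethylsilyloxy)cyclohexyl]propanenitrile | O=C1[C@@](C)(CCC#N)[C@@H](C(C)=C)CC[C@@]1(C)O[Si](CC)(CC)CC
F2 | step 8 | cis-fused 2,5,5,8a-tetramethyl-2-(triethylsilyloxy)hexahydronaphthalene-1,6-dione (3,9-diketone) | O=C1[C@@]2(C)CCC(=O)C(C)(C)[C@H]2CC[C@@]1(C)O[Si](CC)(CC)CC
F3 | step 18 | 9-methylene analogue of 15 (exocyclic C9=C11H2, 3,8-bis-O-TES) | C=C1[C@@]2(C)CC[C@H](O[Si](CC)(CC)CC)C(C)(C)[C@H]2CC[C@@]1(C)O[Si](CC)(CC)CC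
F4 | step 18 | vinyl sulfone (C9=C11H–SO2Ph, 3,8-bis-O-TES) | O=S(=O)(C=C1[C@@]2(C)CC[C@H](O[Si](CC)(CC)CC)C(C)(C)[C@H]2CC[C@@]1(C)O[Si](CC)(CC)CC)c1ccccc1
F5 | step 18 | vinyl sulfone 3,8-diol | O=S(=O)(C=C1[C@@]2(C)CC[C@H](O)C(C)(C)[C@H]2CC[C@@]1(C)O)c1ccccc1
F6 | step 18 | C11 phenyl sulfone 3,8-diol with H-9 cis to O-8 | O=S(=O)(C[C@@H]1[C@@]2(C)CC[C@H](O)C(C)(C)[C@H]2CC[C@@]1(C)O)c1ccccc1
F7 | step 18 | (2E,6E,10E)-12-(tert-butyldiphenylsilyloxy)-3,7,11-trimethyldodeca-2,6,10-trien-1-ol | C/C(=C\CC/C(C)=C/CC/C(C)=C/CO)CO[Si](C(C)(C)C)(c1ccccc1)c1ccccc1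
F8 | step 18 | (2E,6E,10E)-12-(tert-butyldiphenylsilyloxy)-3,7,11-trimethyldodeca-2,6,10-trien-1-yl bromide | C/C(=C\CC/C(C)=C/CC/C(C)=C/CBr)CO[Si](C(C)(C)C)(c1ccccc1)c1ccccc1
F9 | step 18 | 11-(phenylsulfonyl) derivative of 27 (C11 epimers) | C/C(=C\CC/C(C)=C/CC/C(C)=C/CC([C@@H]1[C@@]2(C)CC[C@H](O)C(C)(C)[C@H]2CC[C@@]1(C)O)S(=O)(=O)c1ccccc1)CO[Si](C(C)(C)C)(c1ccccc1)c1ccccc1
F10 | step 15 | C9 spiro-epoxide of 15 (epoxide CH2 cis to the C10 methyl) | C1O[C@]12[C@@]3(C)CC[C@H](O[Si](CC)(CC)CC)C(C)(C)[C@H]3CC[C@@]2(C)O[Si](CC)(CC)CC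
F11 | step 15 | (2E,6E,10E)-12-(tert-butyldiphenylsilyloxy)-3,7,11-trimethyldodeca-2,6,10-trien-1-yl phenyl sulfone | C/C(=C\CC/C(C)=C/CC/C(C)=C/CS(=O)(=O)c1ccccc1)CO[Si](C(C)(C)C)(c1ccccc1)c1ccccc1
F12 | step 15 | 12-(phenylsulfonyl) derivative of 23 (C12 epimers) | C/C(=C\CC/C(C)=C/CC/C(C)=C/C(C[C@]1(O)[C@@]2(C)CC[C@H](O[Si](CC)(CC)CC)C(C)(C)[C@H]2CC[C@@]1(C)O[Si](CC)(CC)CC)S(=O)(=O)c1ccccc1)CO[Si](C(C)(C)C)(c1ccccc1)c1ccccc1
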